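The bonds, rings and skeletons fixed for the key step were checked atom by atom and needed no correction.

**Strategy.** The route rests on making ring A of the apigenin unit (C4a''–C5''–C6''–C7''–C8''–C8a'') last, by benzannulation onto a preformed 4-pyranone. The feature used is that C8'' carries the acacetin C6 aryl and sits next to C8a''–O1'', while the C5'' and C7'' oxygens are meta. An aryl(pyranon-2-yl)ketene supplies C8'', C8a'', C4a'' and C5''; a silyl ynol ether supplies C6'' and C7''. One operation forms C5''–C6'', C7''–C8'' and C4a''–C5'' and gives the whole biflavone skeleton with 5''-OH free. The precursor ketene carries the 5,7-dibenzylated acacetin C6 and a 6-aryl-4-pyranon-2-yl group on its α-carbon and is generated from the corresponding acetic acid.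

Key step: step 12

Remark on the chemistry: the target is written without a descriptor for the tetra-ortho-substituted C6–C8'' axis, so it is taken as the racemate and 28–30 form as racemic atropisomers. The stereocentres of 12, 16, 23, 25 and 27 are racemic and transient.

Step 1
Reactants: 1 acacetin (5,7-dihydroxy-4'-methoxyflavone); 2 benzyl bromide
Product: 3 7-(benzyloxy)-5-hydroxy-4'-methoxyflavone
Conditions: BnBr (1.1 equiv), K2CO3, acetone, reflux
Reagents that add atoms: benzyl bromide (2), BrCc1ccccc1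
Why: Williamson etherification should be selective for the acidic 7-OH because the 5-OH is held in a hydrogen bond to the C4 carbonyl.

Step 2
Reactants: 3 7-(benzyloxy)-5-hydroxy-4'-methoxyflavone; 4 allyl bromide
Product: 5 5-(allyloxy)-7-(benzyloxy)-4'-methoxyflavone
Conditions: allyl bromide, Cs2CO3, DMF, 50 °C
Reagents that add atoms: allyl bromide (4), C=CCBr
Why: With O7 blocked, Williamson alkylation by the reactive allylic halide under Cs2CO3 in DMF should overcome the chelation of the 5-OH.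

Step 3
Reactants: 5 5-(allyloxy)-7-(benzyloxy)-4'-methoxyflavone
Product: 6 6-allyl-7-(benzyloxy)-5-hydroxy-4'-methoxyflavone
Conditions: PhNEt2, 200 °C
Reagents that add atoms: none
Why: The aromatic Claisen rearrangement can deliver the allyl group only to C6, the single free position ortho to O5 (the other is C4a), and tautomerisation restores the chelated 5-OH.

Step 4
Reactants: 6 6-allyl-7-(benzyloxy)-5-hydroxy-4'-methoxyflavone; 2 benzyl bromide
Product: 7 6-allyl-5,7-bis(benzyloxy)-4'-methoxyflavone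
Conditions: BnBr, Cs2CO3, DMF, 60 °C
Reagents that add atoms: benzyl bromide (2), BrCc1ccccc1
Why: Williamson benzylation caps the 5-OH so that both positions ortho to C6 carry ether oxygens, which later prevents a phenol from trapping the ketene.

Step 5
Reactants: 7 6-allyl-5,7-bis(benzyloxy)-4'-methoxyflavone
Product: 8 [5,7-bis(benzyloxy)-4'-methoxyflavon-6-yl]acetaldehyde
Conditions: OsO4 (2 mol %), NaIO4, 2,6-lutidine, dioxane/H2O, rt
Reagents that add atoms: osmium tetroxide, O=[Os](=O)(=O)=O; sodium periodate, [Na+].[O-]I(=O)(=O)=O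
Why: In this Lemieux–Johnson cleavage OsO4 should dihydroxylate the terminal alkene far faster than the electron-poor, conjugated C2=C3 bond of the flavone, and periodate cleaves the diol to the arylacetaldehyde.

Step 6
Reactants: 9 4'-(benzyloxy)acetophenone; 10 ethyl acetate
Product: 11 1-[4-(benzyloxy)phenyl]butane-1,3-dione
Conditions: NaH, EtOAc, THF, reflux; then 1 M HCl
Reagents that add atoms: ethyl acetate (10), CCOC(C)=O
Why: Crossed Claisen condensation of the ketone enolate with ethyl acetate is driven to completion by deprotonation of the β-diketone formed.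

Step 7
Reactants: 11 1-[4-(benzyloxy)phenyl]butane-1,3-dione; 8 [5,7-bis(benzyloxy)-4'-methoxyflavon-6-yl]acetaldehyde
Product: 12 rac-1-[4-(benzyloxy)phenyl]-6-[5,7-bis(benzyloxy)-4'-methoxyflavon-6-yl]-5-hydroxyhexane-1,3-dione
Conditions: 11 (1.3 equiv), LiN(i-Pr)2 (2.6 equiv), THF, −78 to 0 °C; then 8, −78 °C; NH4Cl
Reagents that add atoms: 1-[4-(benzyloxy)phenyl]butane-1,3-dione (11), CC(=O)CC(=O)c1ccc(OCc2ccccc2)cc1
Why: The 1,3-dianion of the β-diketone reacts at its terminal carbon, and aldol addition at −78 °C should outrun enolisation of the aldehyde; the carbinol centre forms without control and is removed in step 8.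

Step 8
Reactants: 12 rac-1-[4-(benzyloxy)phenyl]-6-[5,7-bis(benzyloxy)-4'-methoxyflavon-6-yl]-5-hydroxyhexane-1,3-dione
Product: 14 5,7-bis(benzyloxy)-6-({6-[4-(benzyloxy)phenyl]-4-oxo-4H-pyran-2-yl}methyl)-4'-methoxyflavone, via triketone 13 (not isolated)
Conditions: IBX (1.5 equiv), EtOAc, 75 °C; filter, concentrate; then TsOH·H2O (10 mol %), toluene, 4 Å sieves, 80 °C
Reagents that add atoms: none
Why: IBX oxidises the β-hydroxy ketone to the 1,3,5-triketone without attacking the diketone methylene, and acid-catalysed cyclodehydration of the triketone gives the 2,6-disubstituted 4-pyranone.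

Step 9
Reactants: 14 5,7-bis(benzyloxy)-6-({6-[4-(benzyloxy)phenyl]-4-oxo-4H-pyran-2-yl}methyl)-4'-methoxyflavone; 15 carbon dioxide
Product: 16 rac-2-[5,7-bis(benzyloxy)-4'-methoxyflavon-6-yl]-2-{6-[4-(benzyloxy)phenyl]-4-oxo-4H-pyran-2-yl}acetic acid
Conditions: LiN(SiMe3)2 (2.2 equiv), THF, −78 °C; CO2 (g), −78 to −20 °C; cold 1 M HCl to pH 3; used without storage
Reagents that add atoms: carbon dioxide (15), O=C=O
Why: The methylene between the aryl ring and pyranone C2 is the most acidic C–H (benzylic and vinylogous to the pyranone carbonyl), and lateral carboxylation of its lithium dienolate at the exocyclic carbon is the only C-attack that restores the pyranone.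

Step 10
Reactants: 17 (trimethylsilyl)acetylene; 18 tert-butyl hydroperoxide; 19 triisopropylsilyl trifluoromethanesulfonate
Product: 21 triisopropyl{[(trimethylsilyl)ethynyl]oxy}silane, via lithium ynolate 20 (not isolated)
Conditions: n-BuLi, THF, −78 °C; LiOO-t-Bu (from t-BuOOH and LiN(SiMe3)2), −78 to 0 °C; then TIPSOTf, −78 °C; kept cold
Reagents that add atoms: tert-butyl hydroperoxide (18), CC(C)(C)OO; triisopropylsilyl trifluoromethanesulfonate (19), CC(C)[Si](OS(=O)(=O)C(F)(F)F)(C(C)C)C(C)C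
Why: Oxidation of a lithium acetylide by lithium tert-butyl peroxide gives the ynolate, and the bulky, hard silyl triflate should silylate it on oxygen.

Step 11
Reactants: 21 triisopropyl{[(trimethylsilyl)ethynyl]oxy}silane
Product: 22 (triisopropylsilyloxy)acetylene
Conditions: K2CO3 (10 mol %), MeOH/THF, 0 °C, short time; pentane extraction, distillation
Reagents that add atoms: none
Why: Methanolysis of the C(sp)–SiMe3 bond should be much faster than attack on the hindered triisopropylsilyl ether, so protodesilylation frees the terminal ynol ether.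

Step 12
Reactants: 16 rac-2-[5,7-bis(benzyloxy)-4'-methoxyflavon-6-yl]-2-{6-[4-(benzyloxy)phenyl]-4-oxo-4H-pyran-2-yl}acetic acid; 22 (triisopropylsilyloxy)acetylene
Product: 28 5,7-bis(benzyloxy)-6-{2-[4-(benzyloxy)phenyl]-5-hydroxy-4-oxo-7-(triisopropylsilyloxy)-4H-chromen-8-yl}-4'-methoxyflavone, via acid chloride 23 (not isolated), via ketene 24 (not isolated), via cyclobutenone 25 (not isolated), via dienylketene 26 (not isolated), via cyclohexadienone 27 (not isolated)
Conditions: Me2C=C(Cl)NMe2 (1.1 equiv), CH2Cl2, 0 °C to rt; evaporate; Et3N (1.5 equiv), toluene, rt; filter under Ar; 22 (2.5 equiv), rt then 90 °C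
Reagents that add atoms: (triisopropylsilyloxy)acetylene (22), C#CO[Si](C(C)C)(C(C)C)C(C)C
Why: Et3N dehydrochlorinates acid chloride 23 to ketene 24, which undergoes [2+2] cycloaddition with the ynol ether, the nucleophilic alkyne CH bonding to the ketene carbonyl carbon (C5''–C6'') and the silyloxy carbon to the α-carbon (C7''–C8''), to give cyclobutenone 25. Heating opens 25 by four-electron conrotatory cleavage to dienylketene 26, and ring A closes by a thermal six-electron disrotatory electrocyclisation of the ketene carbon onto pyranone C3 (C4a''–C5'', six-membered carbocycle), after which cyclohexadienone 27 enolises to the chelated 5''-phenol. The closest known reaction type is the benzannulation of aryl- and vinylketenes with alkoxy- or silyloxyacetylenes (Smith–Hoehn naphthol synthesis, Danheiser-type benzannulation), for example diarylketenes with ethoxyacetylene giving 3-alkoxy-1-naphthols. No stereocentre is created, and the C6–C8'' bond becomes a stereogenic biaryl axis only here and forms racemic because nothing in the substrate is chiral. The step needs regioselective cycloaddition, secured by the polarisation of the ynol ether, and closure onto the pyranone, secured because both flavone carbons ortho to C6 carry benzyloxy groups, so closure there cannot aromatise and reverts through the reversible ring opening. Generating the acid chloride under neutral conditions and filtering off triethylammonium chloride before heating keep the pyranone carbonyl and the silyl ynol ether away from acid.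

Step 13
Reactants: 28 5,7-bis(benzyloxy)-6-{2-[4-(benzyloxy)phenyl]-5-hydroxy-4-oxo-7-(triisopropylsilyloxy)-4H-chromen-8-yl}-4'-methoxyflavone
Product: 29 5,7-bis(benzyloxy)-6-{2-[4-(benzyloxy)phenyl]-5,7-dihydroxy-4-oxo-4H-chromen-8-yl}-4'-methoxyflavone
Conditions: Bu4NF, AcOH, THF, 0 °C
Reagents that add atoms: none
Why: Fluoride cleavage of the silyl ether of the acidic 7''-phenol should be fast, and acetic acid buffering leaves both flavone rings and the benzyl ethers untouched.

Step 14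
Reactants: 29 5,7-bis(benzyloxy)-6-{2-[4-(benzyloxy)phenyl]-5,7-dihydroxy-4-oxo-4H-chromen-8-yl}-4'-methoxyflavone
Product: 30 6-[5,7-dihydroxy-2-(4-hydroxyphenyl)-4-oxo-4H-chromen-8-yl]-5,7-dihydroxy-2-(4-methoxyphenyl)-4H-chromen-4-one (target)
Conditions: BCl3, C6HMe5, CH2Cl2, −78 to −40 °C; MeOH
Reagents that add atoms: none
Why: Lewis acid debenzylation with pentamethylbenzene as benzyl cation scavenger should remove the three aryl benzyl ethers at low temperature, where the unchelated 4'-methyl ether is inert to BCl3.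

**Compound list**

1 | acacetin (5,7-dihydroxy-4'-methoxyflavone) | COc1ccc(cc1)-c1cc(=O)c2c(O)cc(O)cc2o1 | starting material
2 | benzyl bromide | BrCc1ccccc1 | starting material
3 | 7-(benzyloxy)-5-hydroxy-4'-methoxyflavone | COc1ccc(cc1)-c1cc(=O)c2c(O)cc(OCc3ccccc3)cc2o1 | intermediate
4 | allyl bromide | C=CCBr | starting material
5 | 5-(allyloxy)-7-(benzyloxy)-4'-methoxyflavone | COc1ccc(cc1)-c1cc(=O)c2c(OCC=C)cc(OCc3ccccc3)cc2o1 | intermediate
6 | 6-allyl-7-(benzyloxy)-5-hydroxy-4'-methoxyflavone | COc1ccc(cc1)-c1cc(=O)c2c(O)c(CC=C)c(OCc3ccccc3)cc2o1 | intermediate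
7 | 6-allyl-5,7-bis(benzyloxy)-4'-methoxyflavone | COc1ccc(cc1)-c1cc(=O)c2c(OCc3ccccc3)c(CC=C)c(OCc3ccccc3)cc2o1 | intermediate
8 | [5,7-bis(benzyloxy)-4'-methoxyflavon-6-yl]acetaldehyde | COc1ccc(cc1)-c1cc(=O)c2c(OCc3ccccc3)c(CC=O)c(OCc3ccccc3)cc2o1 | intermediate
9 | 4'-(benzyloxy)acetophenone | CC(=O)c1ccc(OCc2ccccc2)cc1 | starting material
10 | ethyl acetate | CCOC(C)=O | starting material
11 | 1-[4-(benzyloxy)phenyl]butane-1,3-dione | CC(=O)CC(=O)c1ccc(OCc2ccccc2)cc1 | intermediate
12 | rac-1-[4-(benzyloxy)phenyl]-6-[5,7-bis(benzyloxy)-4'-methoxyflavon-6-yl]-5-hydroxyhexane-1,3-dione (racemic at C5) | COc1ccc(cc1)-c1cc(=O)c2c(OCc3ccccc3)c(CC(O)CC(=O)CC(=O)c3ccc(OCc4ccccc4)cc3)c(OCc3ccccc3)cc2o1 | intermediate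
13 | 1-[4-(benzyloxy)phenyl]-6-[5,7-bis(benzyloxy)-4'-methoxyflavon-6-yl]hexane-1,3,5-trione (not isolated) | COc1ccc(cc1)-c1cc(=O)c2c(OCc3ccccc3)c(CC(=O)CC(=O)CC(=O)c3ccc(OCc4ccccc4)cc3)c(OCc3ccccc3)cc2o1 | intermediate
14 | 5,7-bis(benzyloxy)-6-({6-[4-(benzyloxy)phenyl]-4-oxo-4H-pyran-2-yl}methyl)-4'-methoxyflavone | COc1ccc(cc1)-c1cc(=O)c2c(OCc3ccccc3)c(Cc3cc(=O)cc(-c4ccc(OCc5ccccc5)cc4)o3)c(OCc3ccccc3)cc2o1 | intermediate
15 | carbon dioxide | O=C=O | starting material
16 | rac-2-[5,7-bis(benzyloxy)-4'-methoxyflavon-6-yl]-2-{6-[4-(benzyloxy)phenyl]-4-oxo-4H-pyran-2-yl}acetic acid (racemic at C2) | COc1ccc(cc1)-c1cc(=O)c2c(OCc3ccccc3)c(C(C(=O)O)c3cc(=O)cc(-c4ccc(OCc5ccccc5)cc4)o3)c(OCc3ccccc3)cc2o1 | intermediate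
17 | (trimethylsilyl)acetylene | C#C[Si](C)(C)C | starting material
18 | tert-butyl hydroperoxide | CC(C)(C)OO | starting material
19 | triisopropylsilyl trifluoromethanesulfonate | CC(C)[Si](OS(=O)(=O)C(F)(F)F)(C(C)C)C(C)C | starting material
20 | lithium (trimethylsilyl)ethynolate (not isolated) | [Li+].[O-]C#C[Si](C)(C)C | intermediate
21 | triisopropyl{[(trimethylsilyl)ethynyl]oxy}silane | C[Si](C)(C)C#CO[Si](C(C)C)(C(C)C)C(C)C | intermediate
22 | (triisopropylsilyloxy)acetylene | C#CO[Si](C(C)C)(C(C)C)C(C)C | intermediate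
23 | rac-2-[5,7-bis(benzyloxy)-4'-methoxyflavon-6-yl]-2-{6-[4-(benzyloxy)phenyl]-4-oxo-4H-pyran-2-yl}acetyl chloride (not isolated) | COc1ccc(cc1)-c1cc(=O)c2c(OCc3ccccc3)c(C(C(Cl)=O)c3cc(=O)cc(-c4ccc(OCc5ccccc5)cc4)o3)c(OCc3ccccc3)cc2o1 | intermediate
24 | [6-(4-benzyloxyphenyl)-4-oxo-4H-pyran-2-yl][5,7-bis(benzyloxy)-4'-methoxyflavon-6-yl]ketene (not isolated) | O=C=C(c1cc(=O)cc(-c2ccc(OCc3ccccc3)cc2)o1)c1c(OCc2ccccc2)cc2oc(-c3ccc(OC)cc3)cc(=O)c2c1OCc1ccccc1 | intermediate
25 | rac-4-[5,7-bis(benzyloxy)-4'-methoxyflavon-6-yl]-4-{6-[4-(benzyloxy)phenyl]-4-oxo-4H-pyran-2-yl}-3-(triisopropylsilyloxy)cyclobut-2-en-1-one (racemic at C4, not isolated) | O=C1C=C(O[Si](C(C)C)(C(C)C)C(C)C)C1(c1cc(=O)cc(-c2ccc(OCc3ccccc3)cc2)o1)c1c(OCc2ccccc2)cc2oc(-c3ccc(OC)cc3)cc(=O)c2c1OCc1ccccc1 | intermediate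
26 | (3E)-4-[5,7-bis(benzyloxy)-4'-methoxyflavon-6-yl]-4-{6-[4-(benzyloxy)phenyl]-4-oxo-4H-pyran-2-yl}-3-(triisopropylsilyloxy)buta-1,3-dien-1-one, pyranonyl cis to the ketenyl carbon (not isolated) | O=C=C/C(O[Si](C(C)C)(C(C)C)C(C)C)=C(\c1cc(=O)cc(-c2ccc(OCc3ccccc3)cc2)o1)c1c(OCc2ccccc2)cc2oc(-c3ccc(OC)cc3)cc(=O)c2c1OCc1ccccc1 | intermediate
27 | rac-2-[4-(benzyloxy)phenyl]-8-[5,7-bis(benzyloxy)-4'-methoxyflavon-6-yl]-7-(triisopropylsilyloxy)-4aH-chromene-4,5-dione (racemic at C4a, not isolated) | O=C1C=C(O[Si](C(C)C)(C(C)C)C(C)C)C(c3c(OCc4ccccc4)cc4oc(-c5ccc(OC)cc5)cc(=O)c4c3OCc3ccccc3)=C2OC(c3ccc(OCc4ccccc4)cc3)=CC(=O)C12 | intermediate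
28 | 5,7-bis(benzyloxy)-6-{2-[4-(benzyloxy)phenyl]-5-hydroxy-4-oxo-7-(triisopropylsilyloxy)-4H-chromen-8-yl}-4'-methoxyflavone (racemic axis) | COc1ccc(cc1)-c1cc(=O)c2c(OCc3ccccc3)c(-c3c(O[Si](C(C)C)(C(C)C)C(C)C)cc(O)c4c(=O)cc(-c5ccc(OCc6ccccc6)cc5)oc34)c(OCc3ccccc3)cc2o1 | intermediate
29 | 5,7-bis(benzyloxy)-6-{2-[4-(benzyloxy)phenyl]-5,7-dihydroxy-4-oxo-4H-chromen-8-yl}-4'-methoxyflavone (racemic axis) | COc1ccc(cc1)-c1cc(=O)c2c(OCc3ccccc3)c(-c3c(O)cc(O)c4c(=O)cc(-c5ccc(OCc6ccccc6)cc5)oc34)c(OCc3ccccc3)cc2o1 | intermediate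
30 | 6-[5,7-dihydroxy-2-(4-hydroxyphenyl)-4-oxo-4H-chromen-8-yl]-5,7-dihydroxy-2-(4-methoxyphenyl)-4H-chromen-4-one (racemic axis) | COc1ccc(-c2cc(=O)c3c(O)c(-c4c(O)cc(O)c5c(=O)cc(-c6ccc(O)cc6)oc45)c(O)cc3o2)cc1 | target

**Step count.** Total: 14 steps. Longest linear sequence: 11 steps (steps 1–5, 7–9 and 12–14).

**Steps most likely to fail**

Step 12. The cycloaddition must join the silyloxy carbon to a ketene α-carbon that carries two bulky aryl-type groups. It may therefore be slow enough for ketene dimerisation, attack at the ketene oxygen or decomposition of the ynol ether to compete. Fallback, setting out from acacetin 1 and returning at target 30: the biaryl bond is made by cross-coupling of two complete flavones.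
- Exhaustive benzylation of 1 (BnBr, K2CO3, DMF, 80 °C) would give 5,7-bis(benzyloxy)-4'-methoxyflavone F1.
- Iodination with BnMe3N·ICl2 and CaCO3 in CH2Cl2/MeOH, a reagent that iodinates 5,7-dialkoxyflavones at C6, would give 5,7-bis(benzyloxy)-6-iodo-4'-methoxyflavone F2.
- Commercial apigenin would be perbenzylated to 5,7,4'-tris(benzyloxy)flavone F3 and iodinated at C8 (I2, CF3CO2Ag, CH2Cl2) to 5,7,4'-tris(benzyloxy)-8-iodoflavone F4.
- Miyaura borylation (B2pin2, PdCl2(dppf), KOAc, dioxane, 90 °C) would give the 8-pinacolboronate F5.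
- Suzuki–Miyaura coupling of F2 with F5 (Pd(OAc)2, SPhos, K3PO4, toluene/H2O, 100 °C) would give the 5,7,5'',7'',4'''-penta-O-benzyl biflavone F6.
- Debenzylation of F6 under the conditions of step 14 gives 30.

Step 9. The free acid is a vinylogous β-keto acid and may lose CO2 during acidic work-up and drying, and proton exchange between product carboxylate and unreacted anion may stall the carboxylation. Fallback, setting out from 14 and returning at 16: the carboxyl carbon is introduced as an ester. The lithium dienolate of 14 (LiN(SiMe3)2, THF, −78 °C) is acylated with di-tert-butyl dicarbonate to give tert-butyl 2-[5,7-bis(benzyloxy)-4'-methoxyflavon-6-yl]-2-{6-[4-(benzyloxy)phenyl]-4-oxo-4H-pyran-2-yl}acetate F7, which can be purified and stored. Brief acidolysis (CF3CO2H, CH2Cl2, 0 °C, evaporation) releases 16 under anhydrous conditions directly before step 12.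

Step 11. During C-desilylation, methoxide may also cleave the O–Si bond, or the silyl group may migrate from oxygen to carbon to give a silylketene; the volatile product may also be lost. Fallback, setting out from 19 and returning at 22, replacing steps 10 and 11: the parent ynolate is made directly. Ethyl dibromoacetate with t-BuLi (4 equiv, THF, −78 to 0 °C) would undergo double bromine–lithium exchange and loss of LiOEt from the ester dianion to give lithium ethynolate F8, which is O-silylated with 19 at −78 °C to give 22.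

**Further compounds**

F1 | step 12 | 5,7-bis(benzyloxy)-4'-methoxyflavone | COc1ccc(cc1)-c1cc(=O)c2c(OCc3ccccc3)cc(OCc3ccccc3)cc2o1
F2 | step 12 | 5,7-bis(benzyloxy)-6-iodo-4'-methoxyflavone | COc1ccc(cc1)-c1cc(=O)c2c(OCc3ccccc3)c(I)c(OCc3ccccc3)cc2o1
F3 | step 12 | 5,7,4'-tris(benzyloxy)flavone | O=c1cc(-c2ccc(OCc3ccccc3)cc2)oc2cc(OCc3ccccc3)cc(OCc3ccccc3)c12
F4 | step 12 | 5,7,4'-tris(benzyloxy)-8-iodoflavone | O=c1cc(-c2ccc(OCc3ccccc3)cc2)oc2c(I)c(OCc3ccccc3)cc(OCc3ccccc3)c12
F5 | step 12 | 5,7,4'-tris(benzyloxy)-8-(4,4,5,5-tetramethyl-1,3,2-dioxaborolan-2-yl)flavone | O=c1cc(-c2ccc(OCc3ccccc3)cc2)oc2c(B3OC(C)(C)C(C)(C)O3)c(OCc3ccccc3)cc(OCc3ccccc3)c12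
F6 | step 12 | 5,7-bis(benzyloxy)-6-{5,7-bis(benzyloxy)-2-[4-(benzyloxy)phenyl]-4-oxo-4H-chromen-8-yl}-4'-methoxyflavone (racemic axis) | COc1ccc(cc1)-c1cc(=O)c2c(OCc3ccccc3)c(-c3c(OCc4ccccc4)cc(OCc4ccccc4)c4c(=O)cc(-c5ccc(OCc6ccccc6)cc5)oc34)c(OCc3ccccc3)cc2o1
F7 | step 9 | tert-butyl rac-2-[5,7-bis(benzyloxy)-4'-methoxyflavon-6-yl]-2-{6-[4-(benzyloxy)phenyl]-4-oxo-4H-pyran-2-yl}acetate | COc1ccc(cc1)-c1cc(=O)c2c(OCc3ccccc3)c(C(C(=O)OC(C)(C)C)c3cc(=O)cc(-c4ccc(OCc5ccccc5)cc4)o3)c(OCc3ccccc3)cc2o1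
F8 | step 11 | lithium ethynolate | [Li+].[O-]C#C
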